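## Retrosynthetic overview

1. Last step: one palladium-catalysed allyl transfer frees the C19 acid from its allyl ester and moves the acetate from the tertiary C13 carbinol to C15, creating the 13E alkene.
2. Before that: the C3 carbonyl is removed through its tosylhydrazone, after the C4 methyl has been put on the α face of a bicyclic β-keto ester (ester ends up axial).
3. Key disconnection C4–C5, then C10–C9: oxidation turns the normally nucleophilic α-carbon of an acyclic β-keto ester into an electrophilic radical that attacks the nucleophilic trisubstituted alkene. Ring A closes first and ring B second in one cascade that ends as the 8(17)-alkene, with a chiral copper Lewis acid fixing the absolute configuration.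
4. The acyclic precursor comes from γ-alkylation of the allyl acetoacetate dianion with an ω-bromide made from (6E)-nerolidol (acetylation, SeO2 oxidation, Appel bromination).
5. The tertiary vinyl carbinol acetate end group offers the last radical no 6-endo path, so the cascade stops at the bicycle, and it is the latent (13E)-allylic acetate.

Assumption: commercial trans-nerolidol ((6E), racemic at its carbinol carbon) is used; that carbon (labdane C13) becomes sp2 in the last step, so the intermediates are 1:1 C13 epimer pairs with C13 left undefined in their SMILES, and in step 5 the ligand antipode is chosen on the first analytical run (both are sold; (S,S) is written).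

## Route

Step 1
Reactants: 1 (6E)-nerolidol [(6E)-3,7,11-trimethyldodeca-1,6,10-trien-3-ol]
Product: 2 (6E)-nerolidyl acetate [(6E)-3,7,11-trimethyldodeca-1,6,10-trien-3-yl acetate]
Conditions: Ac2O, Et3N, DMAP (10 mol %), CH2Cl2, 25 °C
Reagents that add atoms: acetic anhydride, CC(=O)OC(C)=O
Why: DMAP-catalysed acylation of the tertiary allylic alcohol gives the acetate that protects the carbinol through the dianion and radical steps and is the migrating group of the last step; no stereocentre is formed.

Step 2
Reactants: 2 (6E)-nerolidyl acetate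
Product: 3 (6E,10E)-12-hydroxy-3,7,11-trimethyldodeca-1,6,10-trien-3-yl acetate
Conditions: SeO2 (0.3 equiv), t-BuOOH (3 equiv), salicylic acid (10 mol %), CH2Cl2, 25 °C
Reagents that add atoms: selenium dioxide, O=[Se]=O; tert-butyl hydroperoxide, CC(C)(C)OO
Why: SeO2/t-BuOOH allylic oxidation (ene reaction then [2,3]-sigmatropic shift) takes the (E)-methyl group of the terminal, least hindered trisubstituted alkene and so gives the (10E)-allylic alcohol.

Step 3
Reactants: 3 (6E,10E)-12-hydroxy-3,7,11-trimethyldodeca-1,6,10-trien-3-yl acetate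
Product: 4 (6E,10E)-12-bromo-3,7,11-trimethyldodeca-1,6,10-trien-3-yl acetate
Conditions: CBr4, PPh3, CH2Cl2, 0 °C
Reagents that add atoms: carbon tetrabromide, BrC(Br)(Br)Br
Why: Appel bromination of the primary allylic alcohol proceeds by SN2 displacement of the oxyphosphonium group with the alkene geometry kept and the tertiary acetate untouched.

Step 4
Reactants: 4 (6E,10E)-12-bromo-3,7,11-trimethyldodeca-1,6,10-trien-3-yl acetate; 5 allyl acetoacetate (prop-2-enyl 3-oxobutanoate)
Product: 7 allyl (6E,10E)-14-acetoxy-6,10,14-trimethyl-3-oxohexadeca-6,10,15-trienoate, via acetoacetate dianion 6 (not isolated)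
Conditions: 5 (1.1 equiv), NaH, THF, 0 °C; n-BuLi, 0 °C; then 4, −78 → −20 °C; cold 0.5 M HCl
Reagents that add atoms: none
Why: Weiler dianion alkylation, in which the γ-carbanion displaces the primary allylic bromide (SN2) at low temperature faster than it attacks the hindered tertiary acetate or rearranges, with both E alkenes retained.

Step 5
Reactants: 7 allyl (6E,10E)-14-acetoxy-6,10,14-trimethyl-3-oxohexadeca-6,10,15-trienoate
Product: 8 allyl 13-acetoxy-3-oxo-18-norlabda-8(17),14-dien-19-oate (trans-decalin; 5α-H; 10β-CH3; 9α-H with the side chain equatorial; C4 epimerisable)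
Conditions: Mn(OAc)3·2H2O (2.1 equiv), Cu(OAc)2·H2O (1.1 equiv), (S,S)-t-Bu-box (1.2 equiv), degassed EtOH, 0 → 25 °C
Reagents that add atoms: none
Why: Proposed new method: the β-keto ester is held as a two-point-bound copper enolate of the chiral bisoxazoline complex and is oxidised by trivalent manganese to the electrophilic, polarity-reversed C4 radical, which adds 6-endo to C5 of the electron-rich (E)-C5=C10 alkene, and the resulting C10 radical adds 6-endo to C9 of the (E)-C8=C9 alkene through a chair–chair array (trans fusion 5α-H/10β-CH3, equatorial 9β side chain) with the tert-butyl groups of the ligand deciding which enantiomeric chair reacts, after which the C8 radical, left with only a slow 6-exo path to the vinyl group beside the quaternary C13, is oxidised by divalent copper with loss of a C17 hydrogen to the exocyclic alkene; closest known reaction types are the Mn(OAc)3/Cu(OAc)2 oxidative free-radical polycyclisation of β-keto esters (Snider type), Lewis-acid-controlled radical cyclisations of chelated β-keto esters and copper–bisoxazoline two-point binding of β-keto esters.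

Step 6
Reactants: 8 allyl 13-acetoxy-3-oxo-18-norlabda-8(17),14-dien-19-oate
Product: 9 allyl 13-acetoxy-3-oxolabda-8(17),14-dien-19-oate (4α-CH3; 4β-CO2allyl axial and cis to the C10 methyl; 5α-H; 9α-H; 10β-CH3)
Conditions: MeI, K2CO3, acetone, 50 °C
Reagents that add atoms: iodomethane, CI
Why: C-methylation of the stabilised β-keto ester enolate, in which MeI approaches C4 from the α face, away from the 1,3-diaxial C10 methyl group, so the methyl becomes 4α (equatorial) and the ester 4β (axial), the classical resin-acid outcome for this alkylation order.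

Step 7
Reactants: 9 allyl 13-acetoxy-3-oxolabda-8(17),14-dien-19-oate
Product: 11 allyl 13-acetoxylabda-8(17),14-dien-19-oate (4S,5R,9S,10R), via tosylhydrazone 10 (not isolated)
Conditions: TsNHNH2, PPTS (10 mol %), EtOH, 70 °C; evaporate; catecholborane, CHCl3, 0 °C; then NaOAc·3H2O, 60 °C
Reagents that add atoms: none
Why: Caglioti–Kabalka deoxygenation, in which catecholborane delivers hydride to the C=N bond of the tosylhydrazone and loss of sulfinate and N2 leaves the C3 methylene, with esters, alkenes and all stereocentres untouched.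

Step 8
Reactants: 11 allyl 13-acetoxylabda-8(17),14-dien-19-oate
Product: 13 15-acetoxyisocupressic acid [(13E)-15-acetoxylabda-8(17),13-dien-19-oic acid; (4S,5R,9S,10R)], via 13-acetoxy acid 12 (not isolated)
Conditions: Pd(PPh3)4 (5 mol %), AcOH (20 equiv), NaOAc (5 equiv), THF, 25 °C then 50 °C; AgNO3–SiO2 chromatography
Reagents that add atoms: acetic acid, CC(=O)O
Why: Tsuji–Trost allyl transfer, in which zerovalent palladium ionises both allylic esters, acetate carries off the C19 allyl group as allyl acetate and returns to the unhindered primary end of the side-chain π-allyl complex whose bulky chain prefers the syn position, so the trisubstituted 13E primary acetate is the main equilibrium product (about 3:1 over 13Z, with the 13Z and tertiary isomers separated and re-equilibrated).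

## Compound list

1 | (6E)-nerolidol, (6E)-3,7,11-trimethyldodeca-1,6,10-trien-3-ol (racemic at C3) | CC(C)=CCC/C(C)=C/CCC(C)(O)C=C | starting material
2 | (6E)-nerolidyl acetate | CC(C)=CCC/C(C)=C/CCC(C)(OC(C)=O)C=C | intermediate
3 | (6E,10E)-12-hydroxy-3,7,11-trimethyldodeca-1,6,10-trien-3-yl acetate | OC/C(C)=C/CC/C(C)=C/CCC(C)(OC(C)=O)C=C | intermediate
4 | (6E,10E)-12-bromo-3,7,11-trimethyldodeca-1,6,10-trien-3-yl acetate | BrC/C(C)=C/CC/C(C)=C/CCC(C)(OC(C)=O)C=C | intermediate
5 | allyl acetoacetate (prop-2-enyl 3-oxobutanoate) | CC(=O)CC(=O)OCC=C | starting material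
6 | sodium lithium dianion of allyl acetoacetate | [CH2-]C(=O)[CH-]C(=O)OCC=C.[Na+].[Li+] | intermediate
7 | allyl (6E,10E)-14-acetoxy-6,10,14-trimethyl-3-oxohexadeca-6,10,15-trienoate | C=CCOC(=O)CC(=O)CC/C(C)=C/CC/C(C)=C/CCC(C)(OC(C)=O)C=C | intermediate
8 | allyl 13-acetoxy-3-oxo-18-norlabda-8(17),14-dien-19-oate (5α-H, 9α-H, 10β-CH3; C4 epimerisable) | C=C1CC[C@@H]2[C@](C)(CCC(=O)C2C(=O)OCC=C)[C@H]1CCC(C)(OC(C)=O)C=C | intermediate
9 | allyl 13-acetoxy-3-oxolabda-8(17),14-dien-19-oate (4α-CH3, 4β-ester, 5α-H, 9α-H, 10β-CH3) | C=C1CC[C@@H]2[C@](C)(CCC(=O)[C@]2(C)C(=O)OCC=C)[C@H]1CCC(C)(OC(C)=O)C=C | intermediate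
10 | C3 p-toluenesulfonylhydrazone of 9 | C=C1CC[C@@H]2[C@](C)(CCC(=NNS(=O)(=O)c3ccc(C)cc3)[C@]2(C)C(=O)OCC=C)[C@H]1CCC(C)(OC(C)=O)C=C | intermediate
11 | allyl 13-acetoxylabda-8(17),14-dien-19-oate (4S,5R,9S,10R) | C=C1CC[C@@H]2[C@](C)(CCC[C@]2(C)C(=O)OCC=C)[C@H]1CCC(C)(OC(C)=O)C=C | intermediate
12 | 13-acetoxylabda-8(17),14-dien-19-oic acid (4S,5R,9S,10R) | C=C1CC[C@@H]2[C@](C)(CCC[C@]2(C)C(=O)O)[C@H]1CCC(C)(OC(C)=O)C=C | intermediate
13 | 15-acetoxyisocupressic acid, (13E)-15-acetoxylabda-8(17),13-dien-19-oic acid (4S,5R,9S,10R) | C=C1CC[C@@H]2[C@](C)(CCC[C@]2(C)C(=O)O)[C@H]1CC/C(C)=C/COC(C)=O | target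

## Step count and risks

Total step count: 8. Longest linear sequence: 8 (1 → 13; 5 is bought and enters at step 4).

Steps most likely to fail:

Step 5 (the bicyclisation). The enantioselectivity is unproven, a racemic path through a manganese enolate may compete, the enolised product 8 can be oxidised further, and some 6-exo closure onto the vinyl group is possible. The fallback sets out from 7 and comes back at 8. It replaces the oxidative cascade by a group-transfer radical chain under a chiral magnesium Lewis acid at low temperature. Selenenylation of 7 (PhSeCl, pyridine, CH2Cl2, 0 °C) gives the α-phenylselanyl keto ester F1. Mg(ClO4)2/(S,S)-t-Bu-box in toluene at −78 °C with Et3B/O2 initiation then gives, by phenylselanyl transfer to the C8 radical, the bicyclic C8 phenyl selenide F2. Oxidation (H2O2, pyridine, CH2Cl2, 0 °C) and selenoxide syn-elimination toward the C17 methyl group gives 8.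

Step 7 (deoxygenation). The C3 ketone is flanked by the quaternary C4 and may condense or reduce sluggishly. The fallback sets out from 9 and comes back at 11. It removes the oxygen by radical C–O cleavage instead. NaBH4 in MeOH at 0 °C attacks from the α face and gives the 3β-alcohol F3. 1,1'-Thiocarbonyldiimidazole with DMAP in toluene at 80 °C gives the imidazolyl thiocarbonate F4. Barton–McCombie reduction (Bu3SnH, AIBN, toluene, 100 °C) gives 11.

Step 8 (allyl transfer). Both allylic esters ionise in one pot, so diene formation, capture of the side-chain π-allyl by the C19 carboxylate and the modest E:Z ratio all cost yield. The fallback sets out from 11 and comes back at 13. It separates the two events and avoids a π-allyl intermediate in the transposition. PdCl2(MeCN)2 (5 mol %) in THF at 25 °C effects a divalent-palladium-catalysed cyclisation-induced [3,3] shift of the tertiary acetate and gives the allyl ester of the target F5. Pd(PPh3)4 (2 mol %) with PhSiH3 in CH2Cl2 at 0 °C then removes the unsubstituted allyl ester faster than the trisubstituted allylic acetate can ionise and gives 13.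

## Further compounds

F1 | step 5 | allyl (6E,10E)-14-acetoxy-6,10,14-trimethyl-3-oxo-2-(phenylselanyl)hexadeca-6,10,15-trienoate | C=CCOC(=O)C([Se]c1ccccc1)C(=O)CC/C(C)=C/CC/C(C)=C/CCC(C)(OC(C)=O)C=C
F2 | step 5 | allyl 13-acetoxy-3-oxo-8-(phenylselanyl)-18-norlabd-14-en-19-oate (5α-H, 9α-H, 10β-CH3; C4 and C8 undefined) | CC1([Se]c2ccccc2)CC[C@@H]2[C@](C)(CCC(=O)C2C(=O)OCC=C)[C@H]1CCC(C)(OC(C)=O)C=C
F3 | step 7 | allyl 13-acetoxy-3β-hydroxylabda-8(17),14-dien-19-oate | C=C1CC[C@@H]2[C@](C)(CC[C@H](O)[C@]2(C)C(=O)OCC=C)[C@H]1CCC(C)(OC(C)=O)C=C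
F4 | step 7 | allyl 13-acetoxy-3β-[(imidazol-1-ylcarbonothioyl)oxy]labda-8(17),14-dien-19-oate | C=C1CC[C@@H]2[C@](C)(CC[C@H](OC(=S)n3ccnc3)[C@]2(C)C(=O)OCC=C)[C@H]1CCC(C)(OC(C)=O)C=C
F5 | step 8 | allyl (13E)-15-acetoxylabda-8(17),13-dien-19-oate | C=C1CC[C@@H]2[C@](C)(CCC[C@]2(C)C(=O)OCC=C)[C@H]1CC/C(C)=C/COC(C)=O
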